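(The readings are calculated from invented constants; scatter was added.)

- In the oak run a leftover of L stands at the last reading: if each X takes one L, about 0.928 M of the 1.28 M charged remains, and X is still rising although the Z column read 0% at 10.0 h.

- oak: Z 0.80 M; L 1.28 M; run made earlier
- flask: Z 1.6 M; L 1.28 M; time 25 h

oak run (percent of the Z charged)

| time / h | X / % | Z / % |
|---|---|---|
| 2.00 | 5 | 70 |
| 5.00 | 18 | 35 |
| 10.0 | 32 | 0 |
| 15.0 | 44 | 0 |

(scatter of a reading: 2 percentage points)

- as a solid, counted per litre of solution: Z
- the analysis behind the earlier runs scatters by 2 percentage points, standard deviation
- at the start none of Z is in solution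

- green: doubling the dissolution coefficient of Z, all else as stated
- violet: doubling the amount of L, all else as stated
- red: doubling the solubility of Z, all else as stated

- the X standing at 25 h, as a percentage of the Z charged
- the change that raises the amount of X at 25 h, in percent of the Z charged most ("none" if none brings more than 2 percentage points) (green / violet / red / none)
- amount of X at 25 h, in percent of the Z charged, after red

- The loose bracket for the flask is wide: the oak run's X at 15.0 h, 0.352 M, is 22.0% of the flask's Z, and c_L allows 80.0% at one L per X.
- The tightening tool is the rate per L, the molarity of X made per hour divided by the charged c_L, read roughly as a pseudo-first-order constant in L.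
- Read from the oak run, from the start to the last reading it is 0.0183 h⁻¹, and over the last stretch 0.0150 h⁻¹, lower but not collapsing after the Z column read 0%.
- My ceiling is an estimate, not a proven limit: it supposes that the flask averages the first value over 25 h, which gives 36.7%.
- My floor is an estimate too: it supposes that the flask, with twice the Z of the oak run, averages the second value over that time, which gives 30.0%.
- The forecast gives 32%, inside this bracket, with violet as the best change and 33% after red, on the ground that “the step looks saturated in dissolved Z and limited by L”.
- The flask gives 32.6%, inside the bracket; violet is best, adding 12 percentage points, and red gives 36.5%.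

    Z ⇌ G, rate k1*(cs1 - [G]) while solid is left; crystals form when [G] > cs1 (solubility = 0.900 M, k = 0.0850 h⁻¹)
    G + L → X (k = 0.130 L mol⁻¹ h⁻¹)
    2 G → E (k = 0.160 L mol⁻¹ h⁻¹)
    2 Z → Q (k = 0.0630 L mol⁻¹ h⁻¹)

- The flask's rate per L over 25 h is 0.0163 h⁻¹, between the two oak values, and 59% of its L stands at 25.0 h. For the same flask charged with 0.32 M of L, the oak values give 7.50% to 9.17% of X, and that flask stands at 10.7%.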